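The slow part of these runs is the late emptying of the pool. By pool I mean substrate plus dormant form, whatever is not yet intermediate or target.

| flask | substrate | partner | remark | time |
|---|---|---|---|---|
| Sunday's | 0.50 M | 1.05 M | run made earlier |  |
| Friday's | 0.75 M | 1.05 M | run made earlier |  |
| Thursday's | 1 M | 0.53 M | run made earlier |  |
| flask | 1.0 M | 1.05 M |  | 3.0 min |

| run | time / min | intermediate / % | target / % | substrate / % |
|---|---|---|---|---|
| Sunday's | 0.167 | 31 | 4 | 34 |
| Sunday's | 0.333 | 36 | 15 | 14 |
| Sunday's | 0.500 | 35 | 22 | 12 |
| Sunday's | 1.00 | 22 | 43 | 6 |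
| Sunday's | 2.00 | 15 | 66 | 4 |
| Sunday's | 4.00 | 9 | 85 | 2 |
| Friday's | 0.167 | 30 | 3 | 37 |
| Friday's | 0.333 | 36 | 15 | 16 |
| Friday's | 0.500 | 38 | 24 | 9 |
| Friday's | 1.00 | 27 | 41 | 2 |
| Friday's | 2.00 | 18 | 64 | 3 |
| Friday's | 4.00 | 10 | 80 | 1 |
| Thursday's | 0.167 | 34 | 3 | 39 |
| Thursday's | 0.250 | 39 | 1 | 23 |
| Thursday's | 0.500 | 44 | 14 | 5 |
| Thursday's | 1.33 | 42 | 30 | 5 |
| Thursday's | 4.00 | 42 | 49 | 0 |

(standard deviation of a reading: 1.5 percentage points)

- what was read earlier has a scatter of 1.5 percentage points, one standard deviation
- steps thought possible: substrate -> intermediate; partner + intermediate -> target; substrate <-> dormant form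

* time, not beyond 3.0 min, at which the flask holds most intermediate
* the amount of intermediate, in percent of the substrate charged, at that time
* earliest time at which at least nineteen twentieths of that best amount are there, in min
* latest time at which they still are, in min

Averaged over Sunday's and Friday's runs, the pool stands at 33.5% at 1.00 min and 8.00% at 4.00 min. My first way reads the fall directly:

leak = ln(early pool / late pool) / elapsed time = 0.477 min⁻¹

The leak, the fraction of the pool passed on to intermediate each minute, is what I carry.

My second way uses substrate readings. At first, substrate falls at 6.02 min⁻¹, far faster than the pool, so I treat the pool's split as steady in the late readings. By the first reading, 55.3% of what left substrate appears as intermediate or target. Late on, free substrate is 15.0% of the pool.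

leak = fall of substrate × share onward × free share = 0.499 min⁻¹

The two ways give 0.477 min⁻¹ and 0.499 min⁻¹. They share the late intermediate and target readings, so their closeness is no independent check. I carry the first. Thursday's run, with about half the partner, still has a pool of 9.00% at 4.00 min. For the asked flask I therefore expect a pool at 3.0 min of:

12.9%

The forecast gives 36% at 0.41 min, with the window from 0.27 min to 0.62 min: “The peak is therefore early and broad.”

The flask gives 37.0% at 0.355 min, earlier than forecast, with the window from 0.237 min to 0.534 min.

    substrate → intermediate (k = 0.0570 s⁻¹)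
    partner + intermediate → target (k = 0.0260 M⁻¹ s⁻¹)
    substrate ⇌ dormant form (K = 3.00, k = 0.0440 s⁻¹)

The flask's pool at 3.00 min is 12.6%, against my 12.9%. I take the neighbour with 0.42 M of partner, the limiting reagent there. With the leak 0.477 min⁻¹, I again expect a pool of 12.9%, so 87.1% has been released. That neighbour holds 1.71% substrate and 10.9% dormant form, as the flask does. Its target is 37.2%, so released minus target gives 49.9%. Its intermediate stands at 50.2%.

The runs were generated by integration with made-up constants, and the scatter is random.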